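A direct plan would keep the pyridine intact: NiCl2(dppp)-catalysed Kumada coupling of 3-bromopyridine A1 with decylmagnesium bromide A2 would give 3-decylpyridine A3; N-acylation with decanoyl chloride A4 and hydride delivery to C4 (LiAlH(O-t-Bu)3/CuBr) would give 1-decanoyl-3-decyl-1,4-dihydropyridine A5; a photochemical 1,3 N→C acyl shift to 1-(5-decyl-1,4-dihydropyridin-3-yl)decan-1-one A6 and DDQ oxidation would give the target.
Its weakest steps would be:
- The photochemical N→C acyl shift from A5 to A6: it has no precedent on 1-acyl-1,4-dihydropyridines, the radical pair formed on N–C(=O) cleavage can recombine at the decyl-bearing carbon or escape the solvent cage, and it needs 254 nm light at high dilution on a product that absorbs there itself.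
- The reductive dearomatisation of A3 to A5: 1,4- versus 1,2-hydride delivery is not controlled by the substrate, and the air-sensitive bis-enamide A5 must be carried on at once.
- The redox detour as a whole: the ring of A3 is reduced and then re-oxidised with DDQ only to move one acyl group from N to C, so most of the sequence builds no skeleton.

**Retrosynthetic overview**
The pyridine ring itself is disconnected: N1–C2, C3–C4 and N1–C6 are all formed in one pot from three acyclic components.
The ring carries H at C2, C4 and C6 and carbon substituents only at C3 (decanoyl) and C5 (decyl). C4–C5(decyl)–C6 is therefore a masked 2-decylmalondialdehyde (aminoacrolein 4, from dodecanal dimethyl acetal and DMF), C2–C3(decanoyl) is the alkyne of silyl ynone 7 (from decanoyl chloride), and N1 is ammonia.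
The ring is the last thing made and is formed directly at the aromatic oxidation level, so the route has no cross-coupling on a halopyridine, no dearomatisation/rearomatisation and no photochemistry.
The two termini of the C3 partner are equivalent, so the ring closure raises no question of orientation.

Key step: step 3

Remark: the target has no stereocentre. The double-bond geometries written for 3, 4, 9 and 10 are the expected ones and are of no consequence, because all of these carbons end up in the aromatic ring.

Step 1
Reactants: 1 1,1-dimethoxydodecane; 2 N,N-dimethylformamide
Product: 4 (E)-2-[(dimethylamino)methylidene]dodecanal, via methoxypropeniminium chloride 3 (not isolated)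
Conditions: POCl3 (2.2 equiv), 2 (excess, as solvent), 0 °C; add 1, 70 °C, 3 h; then ice, aq. K2CO3 to pH 9–10, rt
Reagents that add atoms: N,N-dimethylformamide, CN(C)C=O; water, O
Why: Vilsmeier–Haack formylation in the Arnold manner: under the acidic conditions acetal 1 should lose methanol to the enol ether, whose α-carbon is C-formylated by the chloroiminium salt from 2 and POCl3 to give the vinylogous iminium ether 3, and hydrolysis with aqueous K2CO3 at the methoxy-bearing terminus should leave the stable push–pull aminoacrolein 4 (the general access to 2-alkylmalondialdehyde equivalents from aldehyde acetals; no stereocentre is formed).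

Step 2
Reactants: 5 decanoyl chloride; 6 bis(trimethylsilyl)acetylene
Product: 7 1-(trimethylsilyl)dodec-1-yn-3-one
Conditions: AlCl3 (1.1 equiv), CH2Cl2, 0 °C, 1 h; cold 1 M HCl work-up
Reagents that add atoms: bis(trimethylsilyl)acetylene, C[Si](C)(C)C#C[Si](C)(C)C
Why: Friedel–Crafts-type ipso-acylation of an alkynylsilane: the acylium ion from 5 and AlCl3 should attack 6 to give a β-silyl-stabilised vinyl cation that loses Me3SiCl, and the acyl group deactivates the product towards a second acylation, so the mono-silyl ynone 7 should result.

Step 3
Reactants: 7 1-(trimethylsilyl)dodec-1-yn-3-one; 8 ammonia; 4 (E)-2-[(dimethylamino)methylidene]dodecanal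
Product: 11 1-(5-decylpyridin-3-yl)decan-1-one, via (Z)-1-aminododec-1-en-3-one 9 (not isolated), via aminodienal 10 (not isolated)
Conditions: 8 (7 M in MeOH, 3 equiv), 0 °C to rt, 1 h; concentrate at 25 °C or below; then 4 (1.3 equiv), AcOH, 80 °C, 3 h; aq. NaHCO3 work-up
Reagents that add atoms: ammonia, N; (E)-2-[(dimethylamino)methylidene]dodecanal, CCCCCCCCCC/C(C=O)=C\N(C)C
Why: Methanolic ammonia should cleave the alkynyl–silicon bond of 7 and add to the terminal alkyne carbon to give the hydrogen-bonded enaminone 9, which places nitrogen on the future C2, and excess ammonia is removed before 4 is added so that nitrogen cannot reach the ketone carbon. In AcOH the nucleophilic α-carbon of 9 should attack the protonated push–pull aldehyde 4 at its amino-bearing terminus with loss of dimethylamine (C3–C4 bond) to give aminodienal 10, whose NH2 adds to the remaining aldehyde (N1–C6 bond, 6-exo-trig) and dehydration delivers the ring directly at the aromatic oxidation level; if N–C bond formation comes first, the resulting divinylamine closes by intramolecular aldol condensation at C3–C4 and the same pyridine results. The closest known reaction types are the one-pot Bohlmann–Rahtz pyridine synthesis with silyl ynones and ammonia and the [3+3] condensation of β-enaminones or β-aminocrotonates with 3-aminoacroleins and vinamidinium salts. No stereocentre is formed. The step needs cross-condensation to beat self-condensation of 9 (which would lead to a 2-nonyl-5-acylpyridine): the protonated aldehyde of 4 is a far better electrophile than the vinylogous-amide ketone of 9, 4 is used in excess and, being fully substituted at its central carbon, cannot act as a carbon nucleophile. Orientation is not an issue because both termini of 4 are at the aldehyde oxidation level and both become ring CH (C4 and C6).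

**Compound list**
1 | 1,1-dimethoxydodecane | CCCCCCCCCCCC(OC)OC | starting material
2 | N,N-dimethylformamide | CN(C)C=O | starting material
3 | N-[(2E)-2-decyl-3-methoxyprop-2-en-1-ylidene]-N-methylmethanaminium chloride | CCCCCCCCCC/C(=C\OC)C=[N+](C)C.[Cl-] | intermediate (not isolated)
4 | (E)-2-[(dimethylamino)methylidene]dodecanal | CCCCCCCCCC/C(C=O)=C\N(C)C | intermediate
5 | decanoyl chloride | CCCCCCCCCC(=O)Cl | starting material
6 | bis(trimethylsilyl)acetylene | C[Si](C)(C)C#C[Si](C)(C)C | starting material
7 | 1-(trimethylsilyl)dodec-1-yn-3-one | CCCCCCCCCC(=O)C#C[Si](C)(C)C | intermediate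
8 | ammonia | N | starting material
9 | (Z)-1-aminododec-1-en-3-one | CCCCCCCCCC(=O)/C=C\N | intermediate (not isolated)
10 | (2Z,4E)-4-(aminomethylidene)-2-decyl-5-oxotetradec-2-enal (cyclisation-competent geometry) | N/C=C(C(=O)CCCCCCCCC)\C=C(CCCCCCCCCC)/C=O | intermediate (not isolated)
11 | 1-(5-decylpyridin-3-yl)decan-1-one | CCCCCCCCCCc1cncc(C(=O)CCCCCCCCC)c1 | target

Total step count: 3. Longest linear sequence: 2 steps (step 1 or step 2, then step 3).

**Steps most likely to fail**

1. Step 3 (key step). The primary enaminone 9 may self-condense, or add to ynone not yet consumed, faster than it is intercepted by 4, or it may hydrolyse in the acid and lose the fixed position of nitrogen. The fallback sets out from 4 and comes back at 11. It keeps the same ring construction but uses an enamine that cannot self-condense to a pyridine, and makes the ketone afterwards. Ethyl propiolate and ammonia in methanol at 0 °C would give ethyl (Z)-3-aminoacrylate F1. F1 and 4 in AcOH at 80 °C would give ethyl 5-decylnicotinate F2 by the same [3+3] condensation. Me(MeO)NH·HCl and i-PrMgCl in THF at −20 °C would convert F2 into 5-decyl-N-methoxy-N-methylpyridine-3-carboxamide F3. Nonylmagnesium bromide in THF at 0 °C would then add to F3 and stop at the ketone 11 through the chelated tetrahedral intermediate.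

2. Step 1. Formylation of the long-chain acetal may stay incomplete, the liberated aldehyde may undergo self-aldol condensation or chlorination in the hot acidic medium, and the work-up may over-hydrolyse the product to the water-soluble malondialdehyde enolate. The fallback sets out from 1 and comes back at 11 through step 3. It builds the C3 unit by an oxocarbenium addition in place of the chloroiminium formylation. Acetal 1 would be converted with Me3SiOTf and i-Pr2NEt in CH2Cl2 (−20 °C to rt) into 1-methoxydodec-1-ene F4. F4 would be added to trimethyl orthoformate under BF3·OEt2 catalysis at 0 °C to give 2-decyl-1,1,3,3-tetramethoxypropane F5. F5 would replace 4 in step 3 (AcOH, 80 °C, the acetals being unmasked in the flask) and should give 11.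

3. Step 2. The AlCl3-bound ynone may add HCl, lose its silyl group and polymerise, or the alkyne may be acylated at both ends. The fallback sets out from 5 and comes back at 9. It replaces the electrophilic substitution of the alkynylsilane by a nucleophilic acetylide. Decanoyl chloride 5 with Me(MeO)NH·HCl and pyridine in CH2Cl2 would give N-methoxy-N-methyldecanamide F6. F6 with ethynylmagnesium bromide in THF at 0 °C, followed by an inverse quench into cold aqueous NaHSO4 so that the liberated hydroxylamine does not add to the ynone, would give dodec-1-yn-3-one F7. F7 would be treated at once with methanolic ammonia as in step 3 to give 9.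

**Further compounds**
F1 | step 3 | ethyl (Z)-3-aminoacrylate | CCOC(=O)/C=C\N
F2 | step 3 | ethyl 5-decylnicotinate | CCCCCCCCCCc1cncc(C(=O)OCC)c1
F3 | step 3 | 5-decyl-N-methoxy-N-methylpyridine-3-carboxamide | CCCCCCCCCCc1cncc(C(=O)N(C)OC)c1
F4 | step 1 | 1-methoxydodec-1-ene (E/Z mixture) | CCCCCCCCCCC=COC
F5 | step 1 | 2-decyl-1,1,3,3-tetramethoxypropane | CCCCCCCCCCC(C(OC)OC)C(OC)OC
F6 | step 2 | N-methoxy-N-methyldecanamide | CCCCCCCCCC(=O)N(C)OC
F7 | step 2 | dodec-1-yn-3-one | CCCCCCCCCC(=O)C#C
A1 | direct plan | 3-bromopyridine | Brc1cccnc1
A2 | direct plan | decylmagnesium bromide | CCCCCCCCCC[Mg]Br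
A3 | direct plan | 3-decylpyridine | CCCCCCCCCCc1cccnc1
A4 | direct plan | decanoyl chloride | CCCCCCCCCC(=O)Cl
A5 | direct plan | 1-decanoyl-3-decyl-1,4-dihydropyridine | CCCCCCCCCC(=O)N1C=CCC(CCCCCCCCCC)=C1
A6 | direct plan | 1-(5-decyl-1,4-dihydropyridin-3-yl)decan-1-one | CCCCCCCCCC(=O)C1=CNC=C(CCCCCCCCCC)C1
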